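The data were generated by integration with made-up constants, and the scatter is random.

Count in millimolar of incoming ligand first; percent comes later.

| flask | starting complex | incoming ligand | leaving ligand | capture agent | remark | time |
|---|---|---|---|---|---|---|
| eta | 13 mM | 32.5 mM | 65 mM | 0.26 mM | run made earlier |  |
| alpha | 13 mM | 32.5 mM | 32 mM | 0.26 mM | run made earlier |  |
| delta | 13 mM | 32.5 mM | 49 mM | 0.26 mM | run made earlier |  |
| west | 13 mM | 32.5 mM (fed, over 8.0 min) | 65.0 mM | 0.260 mM | all else is in the flask from the start; the feed brings no volume worth counting | 12 min |
| south | 13 mM (fed, over 8.0 min) | 32.5 mM | 65.0 mM | 0.260 mM | all else is in the flask from the start; the feed brings no volume worth counting | 12 min |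
| south-west | 13 mM (in portions, 3, over 8.0 min) | 32.5 mM | 65.0 mM | 0.260 mM | first portion at the start, last at 8.0 min | 12 min |
| east | 13 mM | 32.5 mM | 65.0 mM | 0.260 mM | everything together at the start | 12 min |

| run | time / min | complex with two exchanged / % |
|---|---|---|
| eta | 1.33 | 16.4 |
| eta | 3.00 | 32.3 |
| eta | 4.00 | 36.7 |
| eta | 6.00 | 45.3 |
| eta | 8.00 | 48.2 |
| alpha | 1.00 | 11.9 |
| alpha | 2.00 | 21.3 |
| alpha | 3.00 | 31.1 |
| alpha | 6.00 | 44.1 |
| alpha | 12.0 | 53.7 |
| delta | 2.50 | 25.2 |
| delta | 5.00 | 40.8 |
| delta | 8.00 | 51.9 |
| delta | 10.0 | 53.5 |
| delta | 12.0 | 52.6 |

(standard deviation of a reading: 1 percentage point)

- what is said of complex with two exchanged includes idle adduct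
- the earlier runs were read with a standard deviation of 1 percentage point
- candidate steps: starting complex + incoming ligand -> leaving ligand + complex with one exchanged; complex with one exchanged + capture agent -> trapped intermediate; complex with one exchanged + incoming ligand -> leaving ligand + complex with two exchanged; complex with two exchanged + incoming ligand <-> idle adduct; 2 incoming ligand -> self-condensation product

- the flask with the highest amount of complex with two exchanged, in percent of the starting complex charged ("all alike" if they lie within 1.5 percentage points) (west / south / south-west / east / all alike)
- final complex with two exchanged, as a percentage of the starting complex charged, in west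
- final complex with two exchanged, as a percentage of the starting complex charged, in south
- final complex with two exchanged, as a percentage of the starting complex charged, in south-west
- final complex with two exchanged, as a percentage of the starting complex charged, in east

What does one starting complex cost? Two incoming ligand, one for each exchange, so 13 mM of complex asks for 26.0 mM and the charge is 32.5 mM. On paper the starting complex is the limiting reagent. That leaves 6.50 mM, the spare ligand, meaning the charge less two for each starting complex.

Does the leaving ligand matter? At 6.00 min the eta run reads 45.3% with 65 mM of it and the alpha run reads 44.1% with 32 mM. With a scatter of 1 percentage point per reading, I see no effect.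

The last two delta readings, 53.5% at 10.0 min and 52.6% at 12.0 min, lie within a scatter of 1 point, so they show no stop. But why does the delta run slow, gaining 25.2% by 2.50 min and 27 points in the whole of the time from there to 12.0 min? I suspect the ligand. Self-condensation, a candidate step, takes two ligand per turn, so 3.25 mM of self-condensation product would eat the spare.

So feed the ligand slowly? That is my lean. Self-condensation goes with [incoming ligand] squared and each exchange with its first power.

And the weak spot? Low [incoming ligand] slows the exchanges too, and the clock stops at 12 min. The spare gives a direction, not a size. I commit to this order: west, where the ligand is fed, above east, where everything goes in at the start, with south, where the complex is fed, at the bottom.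

The forecast puts east first: west 46%, south 25%, south-west 29%, east 53%. Its ground for west is “West suppresses self-condensation, but ligand stays low”.

The flasks give west as highest: west 59.2%, south 26.1%, south-west 31.8%, east 55.4%. West stands 13 points above the forecast.

    starting complex + incoming ligand → leaving ligand + complex with one exchanged (k = 0.297 M⁻¹ s⁻¹)
    complex with one exchanged + capture agent → trapped intermediate (k = 0.0711 M⁻¹ s⁻¹)
    complex with one exchanged + incoming ligand → leaving ligand + complex with two exchanged (k = 0.478 M⁻¹ s⁻¹)
    complex with two exchanged + incoming ligand ⇌ idle adduct, settled at all times (K = 25.9 M⁻¹)
    2 incoming ligand → self-condensation product (k = 0.0992 M⁻¹ s⁻¹)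

Against the spare, east has burned 13.3 mM of ligand into self-condensation product by 12.0 min, twice the spare. West has burned 8.99 mM, and 14.2% of its own charge still stands. Take that step away and the gap between west and south falls from 33 points to 1.6 points, and the highest flask changes.

A neighbour of west charged with 130 mM of incoming ligand has a spare of 104 mM, enough for the exchanges and a heavy burn besides. It ends at 98.2% complex with two exchanged, having burned 87.3 mM.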